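The route rests on disconnecting C6–C7 (germacrane numbering), the bond that joins the α-methylene lactone to the nine-membered oxa-bridged ring (C8, C9, C10, ring O, C3, C4, C5, C6, C7). The key step exploits the fact that C7, the fusion atom of lactone and nine-membered ring, is the γ-terminus of an allyl unit C13–C11=C7 hidden in a 3-(bromomethyl)butenolide. A chromium-mediated intramolecular allylation of the C6 (Z)-enal closes this last ring, sets C6 and C7 and unveils the C11=C13 methylene in one operation. Its precursor is a preformed, C10-quaternary 3(2H)-furanone carrying the enal at C3/C4 and the bromobutenolide on C9; C6 is then inverted during angeloylation.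

Key step: step 14

Numbering: C1 ketone carbon, C2 (=CH), C3 enol-ether carbon, C4 (bears C15H2OH), C5 (=CH), C6 (O-angeloyl), C7, C8 (lactone O), C9 (CH2), C10 (quaternary, methyl C14, ring O), C11 (=C13H2), C12 lactone carbonyl.

Assumption: the chair transition state of step 14 is taken to give the anti (6R) carbinol, and the route is written for that outcome. The opposite outcome is covered in the fallbacks.

**Step 1**
Reactants: 1 (S)-lactic acid; 2 pivalaldehyde
Product: 3 (2S,5S)-2-tert-butyl-5-methyl-1,3-dioxolan-4-one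
Conditions: p-TsOH (cat.), pentane, reflux, Dean–Stark; recrystallisation at −78 °C
Reagents that add atoms: pivalaldehyde (2), CC(C)(C)C=O
Why: Acid-catalysed acetalisation of the α-hydroxy acid (self-regeneration of stereocentres) should favour the cis acetal, which is purified by crystallisation and stores the lactic acid chirality at the acetal carbon.

**Step 2**
Reactants: 3 (2S,5S)-2-tert-butyl-5-methyl-1,3-dioxolan-4-one; 4 allyl bromide
Product: 6 (2S,5R)-2-tert-butyl-5-methyl-5-(prop-2-en-1-yl)-1,3-dioxolan-4-one, via lithium enolate 5 (not isolated)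
Conditions: LiN(i-Pr)2, THF, −78 °C; then allyl bromide, −78 → −30 °C
Reagents that add atoms: allyl bromide (4), C=CCBr
Why: Diastereoselective enolate alkylation, in which the tert-butyl group shields one face of the planar enolate so that allyl enters trans to it and the quaternary C10 is formed as the R centre.

**Step 3**
Reactants: 6 (2S,5R)-2-tert-butyl-5-methyl-5-(prop-2-en-1-yl)-1,3-dioxolan-4-one
Product: 8 2-[(2S,4R)-2-tert-butyl-4-methyl-5-oxo-1,3-dioxolan-4-yl]acetaldehyde, via secondary ozonide 7 (not isolated)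
Conditions: O3, CH2Cl2, −78 °C; then Me2S, −78 °C → rt
Reagents that add atoms: ozone, [O-][O+]=O
Why: Ozonolysis with reductive work-up cleaves the only alkene to the C8 aldehyde while the acetal lactone and the quaternary centre are inert.

**Step 4**
Reactants: 8 2-[(2S,4R)-2-tert-butyl-4-methyl-5-oxo-1,3-dioxolan-4-yl]acetaldehyde; 9 vinylmagnesium bromide
Product: 11 (3R,5S)-5-ethenyl-3-hydroxy-3-methyloxolan-2-one, via hydroxy dioxolanone 10 (not isolated)
Conditions: (CH2=CH)2Zn (from CH2=CHMgBr and ZnCl2, Mg salts precipitated with 1,4-dioxane), (+)-3-exo-morpholinoisoborneol (5 mol %), toluene, −20 → 0 °C; aq. NH4Cl; then p-TsOH (cat.), CH2Cl2, rt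
Reagents that add atoms: vinylmagnesium bromide (9), C=C[Mg]Br, transferred as divinylzinc, C=C[Zn]C=C
Why: Amino-alcohol-catalysed enantioselective alkenylzinc addition should deliver the vinyl group to the Re face of the aldehyde under reagent control (8S), after which acid-catalysed translactonisation of the γ-hydroxy acetal ester releases pivalaldehyde and allows any C8 epimer to be removed as the diastereomeric lactone.

**Step 5**
Reactants: 12 but-2-yne-1,4-diol
Product: 13 4-[(tert-butyldimethylsilyl)oxy]but-2-yn-1-ol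
Conditions: NaH (1.0 equiv), THF, 0 °C → rt; then TBSCl
Reagents that add atoms: tert-butyldimethylsilyl chloride, CC(C)(C)[Si](C)(C)Cl
Why: Monosilylation through the sparingly soluble monosodium alkoxide desymmetrises the diol and protects the future C15 hydroxyl until the last step.

**Step 6**
Reactants: 13 4-[(tert-butyldimethylsilyl)oxy]but-2-yn-1-ol
Product: 15 (2Z)-4-[(tert-butyldimethylsilyl)oxy]-3-iodobut-2-en-1-ol, via cyclic alkenylaluminate 14 (not isolated)
Conditions: NaAlH2(OCH2CH2OCH3)2, THF, 0 °C → rt; then I2, −78 → 0 °C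
Reagents that add atoms: iodine, II
Why: Hydroxyl-directed trans-hydroalumination places aluminium on the distal alkyne carbon (C4) and hydride on C5, and iododealumination with retention gives the (Z)-vinyl iodide, fixing the C4=C5 geometry (iodine, later C3, cis to C6).

**Step 7**
Reactants: 15 (2Z)-4-[(tert-butyldimethylsilyl)oxy]-3-iodobut-2-en-1-ol; 16 trimethylsilylacetylene
Product: 18 (2E)-3-{[(tert-butyldimethylsilyl)oxy]methyl}pent-2-en-4-yn-1-ol, via silylated enynol 17 (not isolated)
Conditions: PdCl2(PPh3)2 (3 mol %), CuI (6 mol %), i-Pr2NH, THF, rt; then K2CO3, MeOH, 0 °C → rt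
Reagents that add atoms: trimethylsilylacetylene (16), C#C[Si](C)(C)C
Why: Sonogashira coupling installs C2–C3 with retention of the alkene geometry (the descriptor changes to E only by priority), and methanolysis removes the alkynyl silyl group while the silyl ether survives.

**Step 8**
Reactants: 18 (2E)-3-{[(tert-butyldimethylsilyl)oxy]methyl}pent-2-en-4-yn-1-ol
Product: 19 tert-butyl(dimethyl){[(2E)-2-ethynyl-4-[(triethylsilyl)oxy]but-2-en-1-yl]oxy}silane
Conditions: TESCl, imidazole, CH2Cl2, 0 °C
Reagents that add atoms: triethylsilyl chloride, CC[Si](CC)(CC)Cl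
Why: Silylation masks the C6 hydroxyl, which would otherwise add to the cis-disposed alkyne (furan formation) once this becomes an ynone, and triethylsilyl can later be removed beside the C15 tert-butyldimethylsilyl ether.

**Step 9**
Reactants: 19 tert-butyl(dimethyl){[(2E)-2-ethynyl-4-[(triethylsilyl)oxy]but-2-en-1-yl]oxy}silane; 11 (3R,5S)-5-ethenyl-3-hydroxy-3-methyloxolan-2-one
Product: 22 (2R)-5-[(2Z)-1-[(tert-butyldimethylsilyl)oxy]-4-[(triethylsilyl)oxy]but-2-en-2-yl]-2-[(2S)-2-hydroxybut-3-en-1-yl]-2-methylfuran-3(2H)-one, via lithium acetylide 20 (not isolated), via hydroxy ynone 21 (not isolated)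
Conditions: 19 (2.2 equiv), n-BuLi (2.1 equiv), THF, −78 °C; then 11, −78 → −40 °C; then MeOH, K2CO3 (0.3 equiv), −40 → 0 °C; aq. NH4Cl
Reagents that add atoms: none
Why: Acetylide addition to the lactone carbonyl (one equivalent is consumed by the tertiary hydroxyl and recovered) opens it to the α'-hydroxy ynone, and the methoxide-buffered quench should trigger 5-endo-dig oxa-Michael addition of the C10 oxygen to C3, the classical 3(2H)-furanone synthesis, leaving C8, C10 and the C4=C5 geometry untouched.

**Step 10**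
Reactants: 22 the furanone of step 9; 23 2-(bromomethyl)acrylic acid
Product: 24 (2S)-1-{(2R)-5-[(2Z)-1-[(tert-butyldimethylsilyl)oxy]-4-[(triethylsilyl)oxy]but-2-en-2-yl]-2-methyl-3-oxo-2,3-dihydrofuran-2-yl}but-3-en-2-yl 2-(bromomethyl)prop-2-enoate
Conditions: DCC, DMAP (10 mol %), CH2Cl2, 0 °C
Reagents that add atoms: 2-(bromomethyl)acrylic acid (23), C=C(CBr)C(=O)O
Why: Steglich esterification of the only free hydroxyl (C8–OH) brings in C11, C12 and C13 and creates the C8–O–C12 bond that fixes the 8,12-lactone regiochemistry.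

**Step 11**
Reactants: 24 the 2-(bromomethyl)acrylate of step 10
Product: 25 (5S)-3-(bromomethyl)-5-({(2R)-5-[(2Z)-1-[(tert-butyldimethylsilyl)oxy]-4-[(triethylsilyl)oxy]but-2-en-2-yl]-2-methyl-3-oxo-2,3-dihydrofuran-2-yl}methyl)furan-2(5H)-one
Conditions: second-generation Grubbs catalyst (5 mol %), CH2Cl2, 40 °C
Reagents that add atoms: none
Why: Ring-closing metathesis between the C7 vinyl group and the acrylate forms the butenolide C7=C11, since initiation occurs at the monosubstituted alkene while the trisubstituted, electron-poor C2=C3 and C4=C5 bonds are inert and C8 is not touched.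

**Step 12**
Reactants: 25 the bromobutenolide of step 11
Product: 26 (5S)-3-(bromomethyl)-5-({(2R)-5-[(2Z)-1-[(tert-butyldimethylsilyl)oxy]-4-hydroxybut-2-en-2-yl]-2-methyl-3-oxo-2,3-dihydrofuran-2-yl}methyl)furan-2(5H)-one
Conditions: PPTS (0.2 equiv), MeOH/CH2Cl2, 0 °C
Reagents that add atoms: none
Why: Acid-catalysed methanolysis cleaves the primary triethylsilyl ether much faster than the tert-butyldimethylsilyl ether, and no free amine is present that could quaternise the allylic bromide.

**Step 13**
Reactants: 26 the allylic alcohol of step 12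
Product: 27 (2Z)-3-[(5R)-5-{[(2S)-4-(bromomethyl)-5-oxo-2,5-dihydrofuran-2-yl]methyl}-5-methyl-4-oxo-4,5-dihydrofuran-2-yl]-4-[(tert-butyldimethylsilyl)oxy]but-2-enal
Conditions: Dess–Martin periodinane, NaHCO3, CH2Cl2, 0 °C → rt
Reagents that add atoms: none
Why: Dess–Martin oxidation gives the (Z)-enal under buffered, non-basic conditions that spare the allylic bromide and the butenolide γ-hydrogen and should not isomerise the C4=C5 bond.

**Step 14**
Reactants: 27 the bromobutenolide enal of step 13
Product: 29 (6R,7S,8S,10R)-tricyclic alcohol (the target skeleton with 6-epi C6–OH and C15–O-tert-butyldimethylsilyl), via allylchromium dichloride 28 (not isolated)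
Conditions: CrCl2 (6 equiv), THF, 2 mM, syringe-pump addition of 27, rt
Reagents that add atoms: none
Why: Divalent chromium reduces the allylic C13–Br bond by two one-electron transfers to the trivalent allylchromium 28, which adds through its γ-carbon C7 to the C6 aldehyde in a six-membered chair transition state, forming C6–C7 and moving the double bond to C11=C13. The closest known reactions are the Nozaki–Hiyama–Kishi (Barbier-type) allylation of aldehydes with 3-(bromomethyl)furan-2(5H)-one and its intramolecular use with 2-(alkoxycarbonyl)allyl bromides to close ten-membered germacranolide rings. The nine-membered ring C8–C9–C10–O–C3–C4–C5–C6–C7 is closed by a 9-exo-trig addition to the aldehyde carbonyl, the lactone and furanone rings being already in place. C7 is controlled by C8, the new bond forming on the butenolide face anti to the C8–C9 bond (trans-fused lactone, 7S), and C6 by the transition state, in which C8 is locked trans to C13 and therefore pseudo-equatorial and the aldehyde substituent C5 is also pseudo-equatorial, which should give the anti carbinol 6R, the C6 epimer of the target that step 15 inverts. The step needs γ- over α-attack (normal for allylchromium), closure over oligomerisation (high dilution, helped by the planar furanone and the Z C4=C5 bond holding C6 near C7) and aldehyde over ketone selectivity (allylchromium reagents do not add to the vinylogous ester C1=O or to the lactone). The silyl ether, the enal geometry, C8 and C10 should not be affected by the neutral conditions.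

**Step 15**
Reactants: 29 the (6R)-alcohol of step 14; 30 angelic acid
Product: 31 15-O-tert-butyldimethylsilyl ether of the target (6S,7R,8S,10R)
Conditions: PPh3, DIAD (betaine preformed), toluene, 0 °C → rt
Reagents that add atoms: angelic acid (30), C/C=C(/C)C(=O)O
Why: Mitsunobu esterification, in which the carboxylate displaces the C6 oxyphosphonium group with inversion (6R → 6S) under neutral conditions that should not isomerise the angelate to the tiglate, allylic transposition being disfavoured because C4 is fully substituted and the allyl cation is destabilised by the furanone.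

**Step 16**
Reactants: 31 the silyl-protected angelate of step 15
Product: 32 target CNP0176514.1
Conditions: HF·pyridine, THF/pyridine, 0 °C → rt
Reagents that add atoms: none
Why: Fluoride-mediated cleavage of the primary silyl ether frees the C15 hydroxyl under mildly acidic conditions that the angelate, the α-methylene lactone and the furanone should tolerate.

**Compound list**

1 | (S)-lactic acid | C[C@H](O)C(=O)O | starting material
2 | pivalaldehyde | CC(C)(C)C=O | starting material
3 | (2S,5S)-2-tert-butyl-5-methyl-1,3-dioxolan-4-one | C[C@@H]1O[C@H](C(C)(C)C)OC1=O | intermediate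
4 | allyl bromide | C=CCBr | starting material
5 | lithium (2S)-2-tert-butyl-5-methyl-1,3-dioxol-4-olate (enolate of 3) | [Li]OC1=C(C)O[C@H](C(C)(C)C)O1 | intermediate
6 | (2S,5R)-2-tert-butyl-5-methyl-5-(prop-2-en-1-yl)-1,3-dioxolan-4-one | C=CC[C@@]1(C)O[C@H](C(C)(C)C)OC1=O | intermediate
7 | secondary ozonide of 6, (2S,5R)-2-tert-butyl-5-methyl-5-[(1,2,4-trioxolan-3-yl)methyl]-1,3-dioxolan-4-one (trioxolane carbon undefined) | C1OOC(C[C@@]2(C)O[C@H](C(C)(C)C)OC2=O)O1 | intermediate
8 | 2-[(2S,4R)-2-tert-butyl-4-methyl-5-oxo-1,3-dioxolan-4-yl]acetaldehyde | O=CC[C@@]1(C)O[C@H](C(C)(C)C)OC1=O | intermediate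
9 | vinylmagnesium bromide | C=C[Mg]Br | starting material
10 | (2S,5R)-2-tert-butyl-5-[(2S)-2-hydroxybut-3-en-1-yl]-5-methyl-1,3-dioxolan-4-one | C=C[C@@H](O)C[C@@]1(C)O[C@H](C(C)(C)C)OC1=O | intermediate
11 | (3R,5S)-5-ethenyl-3-hydroxy-3-methyloxolan-2-one | C=C[C@@H]1C[C@@](C)(O)C(=O)O1 | intermediate
12 | but-2-yne-1,4-diol | OCC#CCO | starting material
13 | 4-[(tert-butyldimethylsilyl)oxy]but-2-yn-1-ol | CC(C)(C)[Si](C)(C)OCC#CCO | intermediate
14 | sodium 2,2-bis(2-methoxyethoxy)-3-{[(tert-butyldimethylsilyl)oxy]methyl}-2,5-dihydro-1,2-oxaaluminol-2-uide (cyclic alkenylaluminate) | [Na+].COCCO[Al-]1(OCCOC)OCC=C1CO[Si](C)(C)C(C)(C)C | intermediate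
15 | (2Z)-4-[(tert-butyldimethylsilyl)oxy]-3-iodobut-2-en-1-ol | OC/C=C(\I)CO[Si](C)(C)C(C)(C)C | intermediate
16 | trimethylsilylacetylene | C#C[Si](C)(C)C | starting material
17 | (2E)-3-{[(tert-butyldimethylsilyl)oxy]methyl}-5-(trimethylsilyl)pent-2-en-4-yn-1-ol | OC/C=C(\C#C[Si](C)(C)C)CO[Si](C)(C)C(C)(C)C | intermediate
18 | (2E)-3-{[(tert-butyldimethylsilyl)oxy]methyl}pent-2-en-4-yn-1-ol | OC/C=C(\C#C)CO[Si](C)(C)C(C)(C)C | intermediate
19 | tert-butyl(dimethyl){[(2E)-2-ethynyl-4-[(triethylsilyl)oxy]but-2-en-1-yl]oxy}silane | CC[Si](CC)(CC)OC/C=C(\C#C)CO[Si](C)(C)C(C)(C)C | intermediate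
20 | lithium acetylide of 19 | [Li]C#C/C(CO[Si](C)(C)C(C)(C)C)=C\CO[Si](CC)(CC)CC | intermediate
21 | (4R,6S,9E)-4,6-dihydroxy-4-methyl-9-{[(tert-butyldimethylsilyl)oxy]methyl}-11-[(triethylsilyl)oxy]undeca-1,9-dien-7-yn-5-one... named here as the α'-hydroxy ynone from 11 and 20: (5R,7S)-5,7-dihydroxy-5-methyl-1-alkenyl-non-8-en-2-yn-4-one with the (Z-configured, C3 cis to C6) silylated butenyl unit on the alkyne | C=C[C@@H](O)C[C@@](C)(O)C(=O)C#C/C(CO[Si](C)(C)C(C)(C)C)=C\CO[Si](CC)(CC)CC | intermediate
22 | (2R)-5-[(2Z)-1-[(tert-butyldimethylsilyl)oxy]-4-[(triethylsilyl)oxy]but-2-en-2-yl]-2-[(2S)-2-hydroxybut-3-en-1-yl]-2-methylfuran-3(2H)-one | C=C[C@@H](O)C[C@@]1(C)OC(=CC1=O)/C(CO[Si](C)(C)C(C)(C)C)=C\CO[Si](CC)(CC)CC | intermediate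
23 | 2-(bromomethyl)acrylic acid | C=C(CBr)C(=O)O | starting material
24 | 2-(bromomethyl)prop-2-enoate ester of 22 at C8–OH | C=C[C@@H](OC(=O)C(=C)CBr)C[C@@]1(C)OC(=CC1=O)/C(CO[Si](C)(C)C(C)(C)C)=C\CO[Si](CC)(CC)CC | intermediate
25 | (5S)-3-(bromomethyl)-5-({(2R)-5-[(2Z)-1-[(tert-butyldimethylsilyl)oxy]-4-[(triethylsilyl)oxy]but-2-en-2-yl]-2-methyl-3-oxo-2,3-dihydrofuran-2-yl}methyl)furan-2(5H)-one | BrCC1=C[C@H](C[C@@]2(C)OC(=CC2=O)/C(CO[Si](C)(C)C(C)(C)C)=C\CO[Si](CC)(CC)CC)OC1=O | intermediate
26 | (5S)-3-(bromomethyl)-5-({(2R)-5-[(2Z)-1-[(tert-butyldimethylsilyl)oxy]-4-hydroxybut-2-en-2-yl]-2-methyl-3-oxo-2,3-dihydrofuran-2-yl}methyl)furan-2(5H)-one | BrCC1=C[C@H](C[C@@]2(C)OC(=CC2=O)/C(CO[Si](C)(C)C(C)(C)C)=C\CO)OC1=O | intermediate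
27 | (2Z)-3-[(5R)-5-{[(2S)-4-(bromomethyl)-5-oxo-2,5-dihydrofuran-2-yl]methyl}-5-methyl-4-oxo-4,5-dihydrofuran-2-yl]-4-[(tert-butyldimethylsilyl)oxy]but-2-enal | BrCC1=C[C@H](C[C@@]2(C)OC(=CC2=O)/C(CO[Si](C)(C)C(C)(C)C)=C\C=O)OC1=O | intermediate
28 | allylchromium dichloride derived from 27 (CrCl2 group in place of Br at C13) | Cl[Cr](Cl)CC1=C[C@H](C[C@@]2(C)OC(=CC2=O)/C(CO[Si](C)(C)C(C)(C)C)=C\C=O)OC1=O | intermediate
29 | (6R,7S,8S,10R)-tricyclic alcohol: target skeleton with free 6-epi C6–OH and C15–O-tert-butyldimethylsilyl | C=C1C(=O)O[C@H]2C[C@@]3(C)OC(=CC3=O)/C(CO[Si](C)(C)C(C)(C)C)=C\[C@@H](O)[C@H]12 | intermediate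
30 | angelic acid, (2Z)-2-methylbut-2-enoic acid | C/C=C(/C)C(=O)O | starting material
31 | 15-O-tert-butyldimethylsilyl ether of the target (6S,7R,8S,10R) | C=C1C(=O)O[C@H]2C[C@@]3(C)OC(=CC3=O)/C(CO[Si](C)(C)C(C)(C)C)=C\[C@H](OC(=O)/C(C)=C\C)[C@H]12 | intermediate
32 | CNP0176514.1 | C=C1C(=O)O[C@H]2C[C@@]3(C)OC(=CC3=O)/C(CO)=C\[C@H](OC(=O)/C(C)=C\C)[C@H]12 | target

**Step count and risks**

Total step count: 16. Longest linear sequence: 12 steps (steps 1–4 or 5–8, then 9–16).

Steps most likely to fail:

1. Step 14 (key step). The chromium-templated closure may show poor facial selectivity (cis-fused lactone, or the other C6 epimer), and reduction of the allylic bromide, oligomerisation or translactonisation of the chromium alkoxide onto C12 may compete with ring closure. Fallback: a Lewis-acid-promoted cyclisation of an isolated allylstannane through an open transition state. It sets out from 25. Hexabutylditin, (Bu3Sn)2, and Pd(PPh3)4 in THF convert the allylic bromide into the allyltributylstannane F1. PPTS in MeOH gives the C6 alcohol F2, and Dess–Martin periodinane the stannyl enal F3. BF3·OEt2 in CH2Cl2 at −78 °C under high dilution then closes C6–C7 with loss of tin and comes back to the route at 29. If the open transition state gives the 6S carbinol F4 instead, F4 is acylated with retention (angelic acid, 2,4,6-trichlorobenzoyl chloride, Et3N, toluene) and the route is rejoined at 31.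

2. Step 15. Backside displacement at the hindered C6 carbinol may be slow, so that elimination towards C7 or conjugate addition of the phosphine to the α-methylene lactone takes over. Fallback: inversion by oxidation and reduction, then acylation with retention. It sets out from 29. Dess–Martin periodinane (NaHCO3, CH2Cl2, 0 °C) gives the C6 enone F5. NaBH4 with CeCl3·7H2O in MeOH at −78 °C (Luche reduction) should deliver hydride to the exposed face of the C6 carbonyl, away from the lactone, to give the 6S alcohol F6; the low temperature limits enolisation at C7. Yamaguchi esterification (angelic acid, 2,4,6-trichlorobenzoyl chloride, Et3N, toluene, then F6, 60 °C) comes back to the route at 31.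

3. Step 11. The ruthenium alkylidene may be diverted by the allylic bromide, or cyclisation onto the 2-substituted acrylate may stall. Fallback: carry C13 through the metathesis as a 4-methoxybenzyl ether and make the bromide afterwards. It sets out from 22 and 23. Treating 23 with 4-methoxybenzyl alcohol and NaH in THF gives 2-{[(4-methoxybenzyl)oxy]methyl}acrylic acid F7. Esterification of 22 with F7 (DCC, DMAP) gives the ester F8, and ring-closing metathesis (second-generation Grubbs catalyst, CH2Cl2, 40 °C) the butenolide ether F9. DDQ in CH2Cl2/pH 7 buffer frees the alcohol F10, and CBr4/PPh3 (CH2Cl2, 0 °C) comes back to the route at 25.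

**Further compounds**

F1 | step 14 | (5S)-3-[(tributylstannyl)methyl] analogue of 25 | CCCC[Sn](CCCC)(CCCC)CC1=C[C@H](C[C@@]2(C)OC(=CC2=O)/C(CO[Si](C)(C)C(C)(C)C)=C\CO[Si](CC)(CC)CC)OC1=O
F2 | step 14 | (5S)-3-[(tributylstannyl)methyl] analogue of 26 (free C6 hydroxyl) | CCCC[Sn](CCCC)(CCCC)CC1=C[C@H](C[C@@]2(C)OC(=CC2=O)/C(CO[Si](C)(C)C(C)(C)C)=C\CO)OC1=O
F3 | step 14 | (5S)-3-[(tributylstannyl)methyl] analogue of 27 (Z-enal) | CCCC[Sn](CCCC)(CCCC)CC1=C[C@H](C[C@@]2(C)OC(=CC2=O)/C(CO[Si](C)(C)C(C)(C)C)=C\C=O)OC1=O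
F4 | step 14 | (6S,7S,8S,10R)-tricyclic alcohol, the C6 epimer of 29 | C=C1C(=O)O[C@H]2C[C@@]3(C)OC(=CC3=O)/C(CO[Si](C)(C)C(C)(C)C)=C\[C@H](O)[C@H]12
F5 | step 15 | (7R,8S,10R)-tricyclic C6 ketone (enone) from 29 | C=C1C(=O)O[C@H]2C[C@@]3(C)OC(=CC3=O)/C(CO[Si](C)(C)C(C)(C)C)=C\C(=O)[C@H]12
F6 | step 15 | (6S,7S,8S,10R)-tricyclic alcohol, the C6 epimer of 29 | C=C1C(=O)O[C@H]2C[C@@]3(C)OC(=CC3=O)/C(CO[Si](C)(C)C(C)(C)C)=C\[C@H](O)[C@H]12
F7 | step 11 | 2-{[(4-methoxybenzyl)oxy]methyl}prop-2-enoic acid | C=C(COCc1ccc(OC)cc1)C(=O)O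
F8 | step 11 | 2-{[(4-methoxybenzyl)oxy]methyl}prop-2-enoate ester of 22 at C8–OH | C=C[C@@H](OC(=O)C(=C)COCc1ccc(OC)cc1)C[C@@]1(C)OC(=CC1=O)/C(CO[Si](C)(C)C(C)(C)C)=C\CO[Si](CC)(CC)CC
F9 | step 11 | (5S)-3-{[(4-methoxybenzyl)oxy]methyl} analogue of 25 | COc1ccc(COCC2=C[C@H](C[C@@]3(C)OC(=CC3=O)/C(CO[Si](C)(C)C(C)(C)C)=C\CO[Si](CC)(CC)CC)OC2=O)cc1
F10 | step 11 | (5S)-3-(hydroxymethyl) analogue of 25 | OCC1=C[C@H](C[C@@]2(C)OC(=CC2=O)/C(CO[Si](C)(C)C(C)(C)C)=C\CO[Si](CC)(CC)CC)OC1=O
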